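**Assumption:** the SMILES is read as the (3R)-chroman-3-ol carrying an (E)-geranyl ether; 1 is used as the dried, anhydrous material.

## Retrosynthetic overview

1. Target 7 ⇐ chroman-3-one 6 by enantioselective reduction of the C3 ketone, which sets the only stereocentre (R).
2. 6 ⇐ aryl 1,1-dimethylpropargyl ether 5. The key C4–C4a bond is closed by the arene attacking an α-oxo gold carbene, an enolonium equivalent made by gold-catalysed N-oxide oxidation of the terminal alkyne.
3. 5 ⇐ phenol 3 + 3-chloro-3-methylbut-1-yne 4; 3 ⇐ 2,4,6-trihydroxyacetophenone 1 + geranyl bromide 2 (para-selective O-alkylation).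
4. Ring order: the benzene ring (ring A) is bought with the acetyl group in place; the pyran ring (ring B) is closed in step 3.

## Route

**Step 1**
Reactants: 1 2,4,6-trihydroxyacetophenone; 2 geranyl bromide, (2E)-1-bromo-3,7-dimethylocta-2,6-diene
Product: 3 1-{4-[(2E)-3,7-dimethylocta-2,6-dien-1-yloxy]-2,6-dihydroxyphenyl}ethan-1-one
Conditions: 2 (1.0 equiv), K2CO3 (1.1 equiv), acetone, 0 °C to rt
Reagents that add atoms: none
Why: Williamson ether synthesis (SN2 on the allylic bromide); the para hydroxyl is the most acidic and the only one not hydrogen-bonded to the acetyl carbonyl, so one equivalent of base and bromide alkylates it selectively, and the aprotic solvent favours O- over C-alkylation.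

**Step 2**
Reactants: 3 1-{4-[(2E)-3,7-dimethylocta-2,6-dien-1-yloxy]-2,6-dihydroxyphenyl}ethan-1-one; 4 3-chloro-3-methylbut-1-yne
Product: 5 1-{4-[(2E)-3,7-dimethylocta-2,6-dien-1-yloxy]-2-hydroxy-6-[(2-methylbut-3-yn-2-yl)oxy]phenyl}ethan-1-one
Conditions: 4 (1.5 equiv), K2CO3 (2 equiv), KI (0.2 equiv), CuI (2 mol%), DMF, 60 °C
Reagents that add atoms: none
Why: Copper-catalysed propargylic etherification of a phenoxide; the two ortho hydroxyls of 3 are equivalent, and after one is alkylated the other is locked in a strong hydrogen bond to the carbonyl and does not react, while 60 °C is well below the onset of the aryl propargyl Claisen rearrangement.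

**Step 3**
Reactants: 5 1-{4-[(2E)-3,7-dimethylocta-2,6-dien-1-yloxy]-2-hydroxy-6-[(2-methylbut-3-yn-2-yl)oxy]phenyl}ethan-1-one
Product: 6 8-acetyl-5-[(2E)-3,7-dimethylocta-2,6-dien-1-yloxy]-7-hydroxy-2,2-dimethyl-2H-chromen-3(4H)-one
Conditions: (Me4tBuXPhos)AuNTf2 (5 mol%), 3,5-dichloropyridine N-oxide (2 equiv, added slowly), 1,2-dichloroethane, 0.05 M, rt
Reagents that add atoms: 3,5-dichloropyridine N-oxide, [O-][n+]1cc(Cl)cc(Cl)c1
Why: Gold-catalysed alkyne oxidation followed by Friedel–Crafts-type carbene arylation: monovalent gold activates the terminal alkyne, the N-oxide attacks the internal carbon and N–O cleavage leaves a catalyst-bound α-oxo gold carbene, an enolonium equivalent whose electrophilic α-carbon is captured in a six-membered closure by the only free ortho carbon (flanked by two oxygens and para to the phenol), joining a ketone α-carbon to a nucleophilic arene carbon; the bulky biaryl phosphine and excess oxidant disfavour direct hydroarylation to the chromene, and no stereocentre is formed.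

**Step 4**
Reactants: 6 8-acetyl-5-[(2E)-3,7-dimethylocta-2,6-dien-1-yloxy]-7-hydroxy-2,2-dimethyl-2H-chromen-3(4H)-one
Product: 7 1-{(3R)-5-[(2E)-3,7-dimethylocta-2,6-dien-1-yloxy]-3,7-dihydroxy-2,2-dimethyl-3,4-dihydro-2H-chromen-8-yl}ethan-1-one
Conditions: (S)-Me-CBS oxazaborolidine (0.3 equiv), catecholborane (2.5 equiv), toluene, –78 to –40 °C; then MeOH, aq. NaHCO3
Reagents that add atoms: none
Why: Corey–Bakshi–Shibata reduction: the C3 ketone binds the oxazaborolidine boron anti to the quaternary C2 (large group, versus the C4 methylene as small group), so the (S)-catalyst delivers hydride to the Si face and gives the (R)-alcohol, while the hydrogen-bonded, electron-rich aryl ketone and the trisubstituted alkenes are inert to catecholborane at low temperature.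

## Compound list

1 | 2,4,6-trihydroxyacetophenone | CC(=O)c1c(O)cc(O)cc1O | starting material
2 | geranyl bromide, (2E)-1-bromo-3,7-dimethylocta-2,6-diene | BrC/C=C(\C)CCC=C(C)C | starting material
3 | 1-{4-[(2E)-3,7-dimethylocta-2,6-dien-1-yloxy]-2,6-dihydroxyphenyl}ethan-1-one | CC(=O)c1c(O)cc(OC/C=C(\C)CCC=C(C)C)cc1O | intermediate
4 | 3-chloro-3-methylbut-1-yne | CC(C)(Cl)C#C | starting material
5 | 1-{4-[(2E)-3,7-dimethylocta-2,6-dien-1-yloxy]-2-hydroxy-6-[(2-methylbut-3-yn-2-yl)oxy]phenyl}ethan-1-one | CC(=O)c1c(O)cc(OC/C=C(\C)CCC=C(C)C)cc1OC(C)(C)C#C | intermediate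
6 | 8-acetyl-5-[(2E)-3,7-dimethylocta-2,6-dien-1-yloxy]-7-hydroxy-2,2-dimethyl-2H-chromen-3(4H)-one | CC(=O)c1c(O)cc(OC/C=C(\C)CCC=C(C)C)c2c1OC(C)(C)C(=O)C2 | intermediate
7 | 1-{(3R)-5-[(2E)-3,7-dimethylocta-2,6-dien-1-yloxy]-3,7-dihydroxy-2,2-dimethyl-3,4-dihydro-2H-chromen-8-yl}ethan-1-one | CC(=O)c1c(O)cc(OC/C=C(\C)CCC=C(C)C)c2c1OC(C)(C)[C@H](O)C2 | target

## Step count and risks

Total step count: 4. Longest linear sequence: 4 steps (1 → 3 → 5 → 6 → 7).

**Step 3 (most likely to fail).** The electron-rich arene may attack the gold-activated alkyne directly (hydroarylation or propargyl Claisen to the 2,2-dimethyl-2H-chromene). The carbene may also be over-oxidised to the keto-aldehyde, or the tertiary propargylic C–O bond may ionise. The fallback sets out from 5 and keeps the same polarity logic with a different carbene source. Cycloaddition of 5 with tosyl azide (CuI, 2,6-lutidine, CHCl3, 0 °C) gives the N-sulfonyl triazole 1-{4-[(2E)-3,7-dimethylocta-2,6-dien-1-yloxy]-2-hydroxy-6-({2-[1-(4-methylbenzenesulfonyl)-1H-1,2,3-triazol-4-yl]propan-2-yl}oxy)phenyl}ethan-1-one F1. Dirhodium tetraoctanoate, Rh2(O2CC7H15)4 (divalent rhodium, 2 mol%), in CHCl3 at 60 °C extrudes nitrogen to an α-imino rhodium carbene, an aza-enolonium equivalent. The same arene carbon captures it to give the enamide N-{8-acetyl-5-[(2E)-3,7-dimethylocta-2,6-dien-1-yloxy]-7-hydroxy-2,2-dimethyl-2H-chromen-3-yl}-4-methylbenzenesulfonamide F2. Mild hydrolysis (oxalic acid, wet THF, rt) then releases the ketone, and the fallback comes back to the route at 6.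

**Step 4.** Face selectivity may be incomplete for this dialkyl ketone, and the boron reagent may be consumed or diverted by the phenol and the chelated aryl ketone. The fallback sets out from 6 and replaces the borane chemistry by biocatalysis. An (R)-selective ketoreductase picked from a commercial panel is used with NADP+ and isopropanol recycling in pH 7 phosphate buffer/DMSO at 30 °C. It reduces only the unhindered dialkyl ketone and comes back to the route at 7. This fallback makes no new compound (F0).

**Step 1.** C-geranylation of the phloroglucinol ring and over-alkylation at an ortho hydroxyl can erode the yield. The fallback sets out from 1 and forms the same ether by redox condensation instead of phenoxide alkylation. A Mitsunobu reaction with geraniol (PPh3, diisopropyl azodicarboxylate, THF, 0 °C to rt) engages only the most acidic, non-chelated para hydroxyl and cannot C-alkylate. It comes back to the route at 3. This fallback makes no new compound (F0).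

## Further compounds

F0 | step 1 | none | none
F1 | step 3 | 1-{4-[(2E)-3,7-dimethylocta-2,6-dien-1-yloxy]-2-hydroxy-6-({2-[1-(4-methylbenzenesulfonyl)-1H-1,2,3-triazol-4-yl]propan-2-yl}oxy)phenyl}ethan-1-one | CC(=O)c1c(O)cc(OC/C=C(\C)CCC=C(C)C)cc1OC(C)(C)c1cn(S(=O)(=O)c2ccc(C)cc2)nn1
F2 | step 3 | N-{8-acetyl-5-[(2E)-3,7-dimethylocta-2,6-dien-1-yloxy]-7-hydroxy-2,2-dimethyl-2H-chromen-3-yl}-4-methylbenzenesulfonamide | CC(=O)c1c(O)cc(OC/C=C(\C)CCC=C(C)C)c2c1OC(C)(C)C(NS(=O)(=O)c1ccc(C)cc1)=C2
F0 | step 4 | none | none
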